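**Retrosynthetic overview**

- Last cut: the C7–CH2–C3' bridge, giving the ring-A phenol with free C7, a one-carbon iminium reagent and the separately made 6-ethyl-4-hydroxy-5-methyl-2-pyrone (ring C).
- The strategy rests on ring A (the benzene ring) carrying oxygen on C4, C6 and C7a and the isobutyryl group on C5. C6–C7–C7a–C3a maps onto an oxygenated diene that already carries ring B, and C4–C5 onto a push–pull alkoxy ynone, so a [4+2] benzannulation forms C3a–C4 and C5–C6.
- Ring B (dihydrofuran) and the only stereocenter, C2, come from (S)-2-(prop-1-en-2-yl)oxirane by terminal opening with methyl acetoacetate dianion and cyclodehydration. No bond to C2 is made or broken afterwards.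
- The C4 oxygen is carried as a 2-(trimethylsilyl)ethyl ether and freed with fluoride. Boron trihalides are avoided: they would threaten the allylic C2–O1 bond and the isopropenyl group, and the free C6 hydroxyl would take up the chelate.
- Order of ring formation: ring B, then ring A; ring C is built apart and joined last.

Key step: step 8

Remark: ring A is numbered as in 2,3-dihydro-1-benzofuran (O1, C2, C3, C3a, C4–C7, C7a). It is assumed that the (S,S)-cobalt salen catalyst leaves the (S)-epoxide, as with other terminal epoxides whose substituent ranks below the ring CH2; the sense is to be confirmed by optical rotation before step 3.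

**Route**

Step 1
Reactants: 1 methacrolein
Product: 2 rac-2-(prop-1-en-2-yl)oxirane
Conditions: Me3S+ I−, NaH, DMSO, 15 → 23 °C; product distilled out under reduced pressure into a cold trap
Reagents that add atoms: trimethylsulfonium iodide, C[S+](C)C.[I-]
Why: Corey–Chaykovsky epoxidation, in which the unstabilised sulfonium ylide adds 1,2 to the enal carbonyl and the betaine closes to the vinyl epoxide; no stereocontrol is needed because the racemate is resolved in step 2.

Step 2
Reactants: 2 rac-2-(prop-1-en-2-yl)oxirane
Product: 3 (2S)-2-(prop-1-en-2-yl)oxirane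
Conditions: (S,S)-(salen)Co(OAc) [(S,S)-N,N'-bis(3,5-di-tert-butylsalicylidene)cyclohexane-1,2-diaminocobalt acetate, trivalent cobalt] (0.5 mol%), H2O (0.55 equiv), neat, 0 → 23 °C; distillation
Reagents that add atoms: none
Why: Hydrolytic kinetic resolution of a terminal epoxide, in which the chiral cobalt salen catalyst should hydrolyse the (R)-enantiomer selectively, so that the volatile (S)-epoxide carrying the future C2 configuration is distilled from the diol.

Step 3
Reactants: 4 methyl acetoacetate; 3 (2S)-2-(prop-1-en-2-yl)oxirane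
Product: 5 methyl (6R)-6-hydroxy-7-methyl-3-oxooct-7-enoate
Conditions: 4 (1.5 equiv): NaH, THF, 0 °C; n-BuLi, 0 °C; then 3, 0 → 23 °C; aq. NH4Cl
Reagents that add atoms: none
Why: Alkylation of a β-keto ester dianion at its terminal carbon by SN2 opening of the epoxide at the unhindered CH2, which leaves the C–O stereocenter untouched (the descriptor changes from S to R only because the CIP priorities change).

Step 4
Reactants: 5 methyl (6R)-6-hydroxy-7-methyl-3-oxooct-7-enoate
Product: 6 methyl (2E)-2-[(5R)-5-(prop-1-en-2-yl)oxolan-2-ylidene]acetate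
Conditions: (CO2H)2 (cat.), 4 Å MS, CH2Cl2, 40 °C
Reagents that add atoms: none
Why: Acid-catalysed cyclodehydration of a γ-hydroxy ketone (five-membered hemiketal, then loss of water into conjugation with the ester) to the 2-alkylidene tetrahydrofuran; the C–O bond of the stereocenter is not broken, and the expected (E)-geometry is not required because it is erased in step 5.

Step 5
Reactants: 6 methyl (2E)-2-[(5R)-5-(prop-1-en-2-yl)oxolan-2-ylidene]acetate
Product: 7 (2R)-5-[(E)-2-methoxy-2-(trimethylsilyloxy)ethenyl]-2-(prop-1-en-2-yl)-2,3-dihydrofuran (either ketene acetal geometry serves)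
Conditions: LDA, THF, −78 °C; Me3SiCl, −78 → 0 °C; pentane, filtration under argon; used crude
Reagents that add atoms: chlorotrimethylsilane, C[Si](C)(C)Cl
Why: γ-Deprotonation of a β-alkoxy enoate at the ring CH2 next to the enol ether carbon and O-silylation of the extended enolate, the standard preparation of vinylogous silyl ketene acetals from 3-alkoxy-2-enoates.

Step 6
Reactants: 8 2-(trimethylsilyl)ethanol; 9 trichloroethylene
Product: 10 [2-{[(E)-1,2-dichloroethenyl]oxy}ethyl](trimethyl)silane
Conditions: KH, THF, 0 °C; Cl2C=CHCl, −50 → 23 °C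
Reagents that add atoms: none
Why: Elimination–addition, in which the alkoxide generates dichloroacetylene from trichloroethylene and adds to it in the anti sense to give the (E)-1,2-dichlorovinyl ether, the usual entry to alkoxyacetylenes from alcohols.

Step 7
Reactants: 10 [2-{[(E)-1,2-dichloroethenyl]oxy}ethyl](trimethyl)silane; 11 N-methoxy-N-methylisobutyramide
Product: 13 4-methyl-1-[2-(trimethylsilyl)ethoxy]pent-1-yn-3-one, via lithium alkoxyacetylide 12 (not isolated)
Conditions: n-BuLi (2.2 equiv), THF, −78 → −40 °C; then 11, −78 → 0 °C; aq. NH4Cl; rapid filtration through Et3N-deactivated SiO2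
Reagents that add atoms: none
Why: Dehydrochlorination and chlorine–lithium exchange give the lithium alkoxyacetylide, and its Weinreb ketone synthesis with the amide stops at the ynone because the chelated tetrahedral adduct persists until work-up.

Step 8
Reactants: 7 (2R)-5-[(E)-2-methoxy-2-(trimethylsilyloxy)ethenyl]-2-(prop-1-en-2-yl)-2,3-dihydrofuran; 13 4-methyl-1-[2-(trimethylsilyl)ethoxy]pent-1-yn-3-one
Product: 15 1-[(2R)-6-hydroxy-2-(prop-1-en-2-yl)-4-[2-(trimethylsilyl)ethoxy]-2,3-dihydro-1-benzofuran-5-yl]-2-methylpropan-1-one, via cyclohexadiene cycloadduct 14 (not isolated)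
Conditions: 7 (1.5 equiv), PhMe, 0 → 50 °C; then SiO2, CH2Cl2, 23 °C
Reagents that add atoms: none
Why: Proposed new method: the γ-carbon of the vinylogous silyl ketene acetal (ring carbon of 7, future C3a) should attack the alkoxy-bearing alkyne carbon of 13 (future C4), and the allenolate carbon so formed (C5) should close on the silyloxy oxocarbenium carbon (C6), an asynchronous [4+2] cycloaddition (in the limit a Mukaiyama–Michael addition followed by ring closure) that gives cycloadduct 14. Ring A, the only ring formed, is thus closed as a six-membered carbocycle by the two bonds C3a–C4 and C5–C6, and 14 aromatises by loss of MeOSiMe3 from C6 and enolisation of the C3a hydrogen, the C6 hydroxyl ending hydrogen-bonded to the C5 ketone. The closest known reaction type is the Diels–Alder benzannulation of 1-alkoxy-1-silyloxy-3-oxy dienes with acetylenic ketones and esters, together with the formal [3+3] cyclisation of 1,3-bis(silyloxy) dienes with 3-alkoxy enones; a 1-alkoxyalk-1-yn-3-one has not been shown as the two-carbon partner, nor a diene whose terminus lies in a dihydrofuran. No stereocenter that survives is created (C3a and C6 of 14 become sp2) and C2 takes no part, so its configuration from step 2 is kept. The step needs regioselectivity (C3a to C4, not to C5) and chemoselectivity for the alkyne over the ketone carbonyl; the first is secured by the matched polarisation of the partners (largest HOMO coefficient at C3a, electrophilic β-carbon of the push–pull ynone), the second by running the reaction thermally without a Lewis acid, and the s-cis diene is accessible because the inside position at C3a carries hydrogen.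

Step 9
Reactants: 15 1-[(2R)-6-hydroxy-2-(prop-1-en-2-yl)-4-[2-(trimethylsilyl)ethoxy]-2,3-dihydro-1-benzofuran-5-yl]-2-methylpropan-1-one
Product: 16 1-[(2R)-4,6-dihydroxy-2-(prop-1-en-2-yl)-2,3-dihydro-1-benzofuran-5-yl]-2-methylpropan-1-one
Conditions: Bu4NF (3 equiv), THF, 23 → 50 °C; aq. NH4Cl
Reagents that add atoms: none
Why: Fluoride-induced β-elimination of the aryl 2-(trimethylsilyl)ethyl ether releases ethene, Me3SiF and the C4 phenoxide (a leaving group helped by the ortho ketone) under conditions that leave the allylic aryl ether of ring B and the isopropenyl group alone.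

Step 10
Reactants: 17 methyl 3-oxopentanoate; 18 N-methoxy-N-methylpropanamide
Product: 19 methyl 4-methyl-3,5-dioxoheptanoate
Conditions: 17 (2.2 equiv): NaH, THF, 0 °C; n-BuLi, 0 °C; then 18, −78 → 0 °C; aq. HCl
Reagents that add atoms: none
Why: Claisen-type γ-acylation of a β-keto ester dianion with a Weinreb amide, the excess dianion taking up the acidic proton of the product.

Step 11
Reactants: 19 methyl 4-methyl-3,5-dioxoheptanoate
Product: 20 6-ethyl-4-hydroxy-5-methyl-2H-pyran-2-one
Conditions: DBU, PhMe, 110 °C; aq. HCl
Reagents that add atoms: none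
Why: Base-mediated lactonisation of a 3,5-dioxo ester through the enol oxygen of the C5 ketone gives the 4-hydroxy-2-pyrone with loss of methanol.

Step 12
Reactants: 20 6-ethyl-4-hydroxy-5-methyl-2H-pyran-2-one; 16 1-[(2R)-4,6-dihydroxy-2-(prop-1-en-2-yl)-2,3-dihydro-1-benzofuran-5-yl]-2-methylpropan-1-one
Product: 23 6-ethyl-4-hydroxy-3-{[(2R)-4,6-dihydroxy-5-(2-methylpropanoyl)-2-(prop-1-en-2-yl)-2,3-dihydro-1-benzofuran-7-yl]methyl}-5-methyl-2H-pyran-2-one, via pyrone Mannich base 21 (not isolated), via methylidene pyrandione 22 (not isolated)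
Conditions: 20, CH2=NMe2+ I− (1.05 equiv), MeCN, 23 °C; then 16, 60 °C
Reagents that add atoms: dimethylmethylideneammonium iodide, C=[N+](C)C.[I-]
Why: Mannich reaction of the pyrone at C3, thermal loss of dimethylamine to the 3-methylidene pyran-2,4-dione and Michael-type (Friedel–Crafts) addition of C7, the only free carbon of ring A and flanked by the C6 hydroxyl and O1, should give the methylene-bridged target without touching C2.

**Compound list**

1 | methacrolein (2-methylprop-2-enal) | C=C(C)C=O | starting material
2 | rac-2-(prop-1-en-2-yl)oxirane | C=C(C)C1CO1 | intermediate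
3 | (2S)-2-(prop-1-en-2-yl)oxirane | C=C(C)[C@H]1CO1 | intermediate
4 | methyl acetoacetate (methyl 3-oxobutanoate) | COC(=O)CC(C)=O | starting material
5 | methyl (6R)-6-hydroxy-7-methyl-3-oxooct-7-enoate | C=C(C)[C@H](O)CCC(=O)CC(=O)OC | intermediate
6 | methyl (2E)-2-[(5R)-5-(prop-1-en-2-yl)oxolan-2-ylidene]acetate | C=C(C)[C@H]1CC/C(=C\C(=O)OC)O1 | intermediate
7 | (2R)-5-[(E)-2-methoxy-2-(trimethylsilyloxy)ethenyl]-2-(prop-1-en-2-yl)-2,3-dihydrofuran | C=C(C)[C@H]1CC=C(/C=C(\OC)O[Si](C)(C)C)O1 | intermediate
8 | 2-(trimethylsilyl)ethanol | C[Si](C)(C)CCO | starting material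
9 | trichloroethylene | ClC=C(Cl)Cl | starting material
10 | [2-{[(E)-1,2-dichloroethenyl]oxy}ethyl](trimethyl)silane | C[Si](C)(C)CCO/C(Cl)=C\Cl | intermediate
11 | N-methoxy-N-methylisobutyramide (N-methoxy-N,2-dimethylpropanamide) | CON(C)C(=O)C(C)C | starting material
12 | lithium 2-[2-(trimethylsilyl)ethoxy]ethyn-1-ide | [Li+].[C-]#COCC[Si](C)(C)C | intermediate
13 | 4-methyl-1-[2-(trimethylsilyl)ethoxy]pent-1-yn-3-one | C[Si](C)(C)CCOC#CC(=O)C(C)C | intermediate
14 | 1-[(2R)-6-methoxy-2-(prop-1-en-2-yl)-6-(trimethylsilyloxy)-4-[2-(trimethylsilyl)ethoxy]-2,3,3a,6-tetrahydro-1-benzofuran-5-yl]-2-methylpropan-1-one (C3a and C6 unassigned, transient) | C=C(C)[C@H]1CC2C(OCC[Si](C)(C)C)=C(C(=O)C(C)C)C(OC)(O[Si](C)(C)C)C=C2O1 | intermediate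
15 | 1-[(2R)-6-hydroxy-2-(prop-1-en-2-yl)-4-[2-(trimethylsilyl)ethoxy]-2,3-dihydro-1-benzofuran-5-yl]-2-methylpropan-1-one | C=C(C)[C@H]1Cc2c(OCC[Si](C)(C)C)c(C(=O)C(C)C)c(O)cc2O1 | intermediate
16 | 1-[(2R)-4,6-dihydroxy-2-(prop-1-en-2-yl)-2,3-dihydro-1-benzofuran-5-yl]-2-methylpropan-1-one | C=C(C)[C@H]1Cc2c(O)c(C(=O)C(C)C)c(O)cc2O1 | intermediate
17 | methyl 3-oxopentanoate | CCC(=O)CC(=O)OC | starting material
18 | N-methoxy-N-methylpropanamide | CCC(=O)N(C)OC | starting material
19 | methyl 4-methyl-3,5-dioxoheptanoate | CCC(=O)C(C)C(=O)CC(=O)OC | intermediate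
20 | 6-ethyl-4-hydroxy-5-methyl-2H-pyran-2-one | CCc1oc(=O)cc(O)c1C | intermediate
21 | 3-[(dimethylamino)methyl]-6-ethyl-4-hydroxy-5-methyl-2H-pyran-2-one | CCc1oc(=O)c(CN(C)C)c(O)c1C | intermediate
22 | 6-ethyl-5-methyl-3-methylidene-2H-pyran-2,4(3H)-dione | CCC1=C(C)C(=O)C(=C)C(=O)O1 | intermediate
23 | 6-ethyl-4-hydroxy-3-{[(2R)-4,6-dihydroxy-5-(2-methylpropanoyl)-2-(prop-1-en-2-yl)-2,3-dihydro-1-benzofuran-7-yl]methyl}-5-methyl-2H-pyran-2-one | C=C(C)[C@H]1Cc2c(O)c(C(=O)C(C)C)c(O)c(Cc3c(O)c(C)c(CC)oc3=O)c2O1 | target

**Step count**

Total: 12 steps. Longest linear sequence: 8 steps (1, 2, 3, 4, 5, 8, 9, 12).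

**Steps most likely to fail**

1. Step 8 (Proposed new method). The push–pull ynone may be too weak an acceptor, so that protodesilylation of the diene, attack at the ketone carbonyl, or bonding through C7 instead of C3a outruns the wanted C3a–C4 bond formation. The fallback makes the same two ring bonds one after the other by known enolate chemistry. It sets out from ester 6 and Weinreb amide 11 and comes back at 16, so that steps 5 to 9 are not needed. The lithium dienolate of 6 (LDA, THF, −78 °C) would be acylated at ring carbon C3 (the γ-position, future C3a) with N-methoxy-N-methylacetamide to give methyl (2E)-2-[(5R)-3-acetyl-5-(prop-1-en-2-yl)oxolan-2-ylidene]acetate F1. The dianion of F1 (2.2 equiv LDA) would be acylated at the acetyl methyl with 11, the terminal acylation of a β-dicarbonyl dianion as in step 10, to give methyl (2E)-2-[(5R)-3-(4-methyl-3-oxopentanoyl)-5-(prop-1-en-2-yl)oxolan-2-ylidene]acetate F2. Intramolecular Claisen condensation of the doubly activated CH2 of F2 (future C5) on the ester carbon (future C6) with NaOMe in MeOH, followed by enolisation, would give 16 with loss of methanol.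

2. Step 3. The hard dianion may open the vinyl epoxide slowly and in part at the allylic carbon or in the SN2' sense, which would erode yield and purity of 5. The fallback uses a soft nucleophile that takes vinyl epoxides at the terminal CH2; it sets out from epoxide 3 and comes back at 5. Dimethyl malonate with NaOMe in MeOH would open 3 and lactonise to methyl (5R)-2-oxo-5-(prop-1-en-2-yl)oxolane-3-carboxylate F3. Saponification with LiOH, acidification and warming in toluene would decarboxylate it to (5R)-5-(prop-1-en-2-yl)oxolan-2-one F4. Single addition of the lithium enolate of methyl acetate (LDA, MeOAc, THF, −78 °C) to the lactone carbonyl of F4 would then give a hemiketal that is the ring tautomer of 5 and enters step 4 as such.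

3. Step 12. The methylidene pyrandione may be captured by a second pyrone (homo-coupling to the bis-pyrone methane), or the Mannich equilibria may scramble the methylene between the partners. The fallback reverses the roles so that the one-carbon unit is fixed on ring A first; it sets out from 16 and comes back at 23. Aminomethylation of 16 at C7 with dimethylmethylideneammonium iodide (CH2Cl2, 23 °C) would give 1-[(2R)-7-[(dimethylamino)methyl]-4,6-dihydroxy-2-(prop-1-en-2-yl)-2,3-dihydro-1-benzofuran-5-yl]-2-methylpropan-1-one F5, which is purified. Heating F5 with pyrone 20 (dioxane, 90 °C) would expel dimethylamine to the ortho-quinone methide of ring A, which C3 of the pyrone traps to give 23.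

**Further compounds**

F1 | step 8 | methyl (2E)-2-[(5R)-3-acetyl-5-(prop-1-en-2-yl)oxolan-2-ylidene]acetate | C=C(C)[C@H]1CC(C(C)=O)/C(=C\C(=O)OC)O1
F2 | step 8 | methyl (2E)-2-[(5R)-3-(4-methyl-3-oxopentanoyl)-5-(prop-1-en-2-yl)oxolan-2-ylidene]acetate | C=C(C)[C@H]1CC(C(=O)CC(=O)C(C)C)/C(=C\C(=O)OC)O1
F3 | step 3 | methyl (5R)-2-oxo-5-(prop-1-en-2-yl)oxolane-3-carboxylate | C=C(C)[C@H]1CC(C(=O)OC)C(=O)O1
F4 | step 3 | (5R)-5-(prop-1-en-2-yl)oxolan-2-one | C=C(C)[C@H]1CCC(=O)O1
F5 | step 12 | 1-[(2R)-7-[(dimethylamino)methyl]-4,6-dihydroxy-2-(prop-1-en-2-yl)-2,3-dihydro-1-benzofuran-5-yl]-2-methylpropan-1-one | C=C(C)[C@H]1Cc2c(O)c(C(=O)C(C)C)c(O)c(CN(C)C)c2O1
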